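## Structural features

The target is 2,3,4,6-tetrabromo-1-methyl-1H-indole (C9H5Br4N). A benzene ring (ring A: C3a, C4, C5, C6, C7, C7a) is fused along the C3a–C7a bond to a pyrrole ring (ring B: N1, C2, C3, C3a, C7a). N1 carries a methyl group, C2 and C3 of ring B and C4 and C6 of ring A carry bromine, and C5 and C7 are the only ring C–H positions. The molecule is flat and has no stereocentre, so no stereochemical relationship has to be controlled. The fragile elements are the four C–Br bonds (intolerant of low-valent metals, organolithium reagents, strong reductants and prolonged light) and the electron-rich 2,3-dibromopyrrole half (sensitive to acid and oxidants). The real difficulty is positional: electrophilic bromination of an indole goes to C3, then C2, then C5 or C6, and never cleanly to C4 together with C6. The C3 and C4 bromines also sit in a crowded peri relationship. The key step exploits the bromine at C4: an aryl group joined to the side chain through C3a has one ortho carbon blocked by bromine and one free ortho C–H, the future C7a, so a nitrogen held on C2 can bond to ring A at one position only.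

## Logic of the disconnections

**10 back to 8 (through 9).** The C2–Br and C3–Br bonds are cut first; C3 returns to C–H and C2 to C–CO2H. These are the two bromines that an electrophilic bromine source can place with certainty, because C3 is the most nucleophilic carbon and a carboxyl group at C2 can leave as CO2 on ipso attack. The gain is that 8 has no labile pyrrole halogen, and its carboxyl group is inherited at no cost from the ring-forming step, so no separate decarboxylation is needed. The forward step must brominate C3 beside the peri bromine at C4 and then replace the carboxyl group at C2, without touching C5, C7 or the N-methyl group.

**8 back to 6 (through 7).** The N1–CH3 bond is cut and the acid is returned to its ethyl ester. The cut is made here because the ring closure necessarily delivers N–H, and methylation is best done before the pyrrole bromines exist, since N-unsubstituted 2,3-dibromoindoles are labile. The gain is that 6 is the direct product of the key step. The forward step needs only N-alkylation at the single acidic site and an ester hydrolysis mild enough not to decarboxylate.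

**6 back to 4 (through 5).** The N1–C7a bond is cut and ring B is opened. The cut is placed here because the bromine at C4 leaves only one ortho carbon free, so the closure has no regiochemical choice. The gain is a bicyclic heteroarene reduced to a monocyclic arene with a three-carbon side chain, with the nitrogen stored as an azide on the future C2. The forward step must bring that nitrogen to the nitrene level under neutral, metal-free conditions that spare both aryl bromides, and it must favour intramolecular closure over bimolecular decay.

**4 back to 1 and 2 (through 3).** The C2=C3 double bond is cut, the only carbon–carbon bond made in the synthesis. An aldehyde and an active methylene compound result, both commercial, and 1 already carries both benzenoid bromines in the correct relative positions. The forward condensation must run cold enough for the azide group to survive and must go past the aldol stage 3 to the alkene. The Z geometry is expected but is not critical.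

## Other disconnections considered

**Alternative 1:** The cut is C3a–C4: ring A is grown onto a preformed N-methylpyrrole, and both benzenoid bromines are traced back to phenols.
- Forward key step: the acyl Meldrum's acid A1 would be heated in dilute toluene. It should fragment to an acylketene whose ketene carbon acylates the pyrrole β-carbon, and the resulting six-membered diketone should enolise to the diol A2.
- In its favour: the closure is metal-free, the 4,6-pattern is fixed by the chain, and the N-methyl group is present from the start.
- Against it here: oxygen is the wrong substituent. A2 is an electron-rich, oxidation-prone diol that would have to be converted to the bis(triflate) A3. Two C–O to C–Br exchanges on an electron-rich core would follow (for example Pd2(dba)3, a zerovalent palladium source, a bulky biarylphosphine and KBr), a transformation of narrow scope. Only then could C2 and C3 be brominated. Ketene dimerisation also competes unless dilution is high.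
- Comparison, structure: both plans fix the 4,6-relationship by connectivity and are equal there, but the chosen plan buys the two aryl bromines in 1 while this one must create them.
- Comparison, mechanism: acylation by a ketene is at least as dependable as a nitrene closure. On safety this alternative is the better one, since no azide is handled.
- Comparison, step economy: it is clearly inferior, an estimated six to seven steps against four.

**Alternative 2:** The cut is C5–C6, again building ring A on an N-methylpyrrole, but with all the required bromine already on the triene A4. A4 is a 2,3-divinylpyrrole with a 1-bromovinyl group on the β-carbon and a 2,2-dibromovinyl group on the α-carbon.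
- Forward key step: heating A4 with K2CO3 in o-dichlorobenzene near 180 °C should bring about a thermal disrotatory 6π electrocyclisation between the CH2 and CBr2 termini. Loss of HBr from the ring-closed dihydro intermediate should then give the aromatic A5.
- In its favour: A5 has the N-methyl group and the correct dibromo pattern and no carboxyl group to remove, so a single dibromination would finish the synthesis. After the key step this alternative is the better one: one operation against two.
- Against it here: the central double bond of the triene belongs to the pyrrole ring, so the closure costs aromatic stabilisation. One bromine of the CBr2 terminus must turn inward in the transition state. Hot carbonate can dehydrobrominate the vinyl bromides before the ring closes.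
- The larger cost lies before the key step. A4 needs a 2,3-difunctionalised N-methylpyrrole, which electrophilic pyrrole chemistry does not deliver directly (a 2-acylpyrrole is acylated at C4). It also needs a dibromo-olefination and a ketone-to-vinyl-bromide conversion.
- Comparison, structure: regiochemical certainty is equal.
- Comparison, mechanism: both key steps are thermal pericyclic closures followed by loss or shift of hydrogen. The chosen one is driven by irreversible loss of N2, whereas this one stays reversible until HBr is lost. It is again better on azide safety.
- Comparison, step economy: an estimated five or six steps to A4 make it longer overall.

**Alternative 3:** The cut is C3–C3a: ring B is closed from the carbon side on the N-aryl enaminoate A6, a β-(N-methyl-N-arylamino)acrylate whose aryl group is 3,5-dibromophenyl.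
- Forward key step: constant-current electrolysis with a graphite anode, KI as mediator and a platinum cathode in an undivided cell. Anodically formed iodine should iodinate the ester-bearing alkene carbon. The activated carbon should then attack an ortho carbon of the aryl ring, and loss of a proton should give A7 while H2 forms at the cathode.
- In its favour: the aryl group is symmetric, so both ortho carbons are equivalent and regiochemistry is no issue, a point on which it equals the chosen plan. The N-methyl group is in place, and neither an azide nor a chemical oxidant is needed. The carboxyl group ends up at C3, the most nucleophilic indole carbon, where a later ipso-bromodecarboxylation should be easier than at C2. That is a point on which it is better.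
- Against it here: the ring to be attacked is deactivated by two bromines and the carbon attacked is flanked by one of them. The closure therefore depends on the nucleophilicity of a poor arene, whereas the nitrene closure of the chosen plan does not. The new ester lands peri to the C4 bromine. The enaminoate has no substituent at the future C2 to stabilise the oxidised intermediate. Cathodic C–Br reduction is conceivable in an undivided cell.
- Comparison, structure: equal in regiochemical certainty.
- Comparison, mechanism: confidence is lower for this substitution pattern.
- Comparison, step economy: conjugate addition, electrolysis, saponification and bromination make about four steps, equal to the chosen plan.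

Key step: step 2

**Remarks before the steps**

- Structure check: in the key step the aryl C1 becomes C3a, the free ortho carbon C7a, the ortho bromine the C4 bromine and the para bromine the C6 bromine, and Z means azide cis to aryl. Precursor 4 and product 6 are consistent with the target and neither needs correction. 4 is kept as the ethyl ester because this matches the ethoxide base and avoids mixed esters.
- Assumption: 2 is taken as its commercial solution in ethanol and is never concentrated, because its (C + O)/N ratio is 2. 4 (ratio about 4.3) is kept below 40 °C, shielded from light, not dried with heat, and fed to the thermolysis as a xylene solution. No inorganic azide and no acid meets an azide anywhere in the route.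

## Route

Step 1
Reactants: 1 2,4-dibromobenzaldehyde; 2 ethyl azidoacetate
Product: 4 ethyl (2Z)-2-azido-3-(2,4-dibromophenyl)prop-2-enoate, via aldol adduct 3 (not isolated)
Conditions: NaOEt (3.5 equiv), 2 (3.5 equiv), EtOH, −10 °C → 0 °C; cold aq NH4Cl
Reagents that add atoms: none
Why: Knoevenagel condensation: the ethoxide-derived carbanion of 2 adds to the aldehyde to give 3, and E1cB loss of hydroxide should give the conjugated vinyl azide as the thermodynamically preferred Z isomer (azide cis to aryl, ester trans); below 0 °C the azide group and both aryl bromides are inert.

Step 2
Reactants: 4 ethyl (2Z)-2-azido-3-(2,4-dibromophenyl)prop-2-enoate
Product: 6 ethyl 4,6-dibromo-1H-indole-2-carboxylate, via 2H-azirine 5 (not isolated)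
Conditions: xylene, 140 °C, dropwise addition of 4 in xylene over 2 h (final 0.05 M), N2
Reagents that add atoms: none
Why: This is a Hemetsberger–Knittel indole synthesis, the closest known reaction type being the thermolysis of α-azidocinnamates to indole-2-carboxylates. At about 140 °C the vinyl azide loses N2 and gives the 2H-azirine 5, which is in thermal equilibrium with the ring-opened vinyl nitrene. The nitrene nitrogen attacks the single free ortho carbon in a thermal 6π-electron 1,5-electrocyclisation that forms N1–C7a and closes ring B as a five-membered ring, and a suprafacial 1,5-hydrogen shift from C7a to N1 then restores the aromaticity of ring A. No stereocentre is created, because the sp3 carbon of racemic 5 and the transient sp3 C7a both become trigonal in 6. The selectivity needed is regioselectivity between the two ortho carbons, and the substrate secures it: the other ortho carbon bears bromine, an adduct formed there would have no hydrogen to shift and should revert, so the 4,6-dibromo isomer is the only indole that can form. Chemoselectivity follows from the neutral, metal-free conditions, under which both C–Br bonds and the ester are inert. Slow addition to hot, dilute xylene keeps the standing concentration of azide low, which favours the intramolecular closure over bimolecular decay and releases N2 at the feed rate. Either alkene geometry converges on the same azirine, so a minor E component would not be lost.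

Step 3
Reactants: 6 ethyl 4,6-dibromo-1H-indole-2-carboxylate
Product: 8 4,6-dibromo-1-methyl-1H-indole-2-carboxylic acid, via N-methyl ethyl ester 7 (not isolated)
Conditions: MeI (1.3 equiv), K2CO3 (2 equiv), DMSO, rt; then 2 M aq NaOH, 50 °C; then 1 M HCl, pH 2
Reagents that add atoms: iodomethane, CI; sodium hydroxide, [Na+].[OH-]
Why: SN2 N-alkylation of the indolyl anion (the ester-acidified N–H is the only acidic site) is followed in the same pot by BAc2 saponification, whose hydroxide oxygen becomes one carboxyl oxygen; the hydroxide also destroys surplus iodomethane before work-up, and the acid should precipitate on acidification.

Step 4
Reactants: 8 4,6-dibromo-1-methyl-1H-indole-2-carboxylic acid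
Product: 10 2,3,4,6-tetrabromo-1-methyl-1H-indole, via 3-bromo acid 9 (not isolated)
Conditions: NBS (2.1 equiv), LiOAc (0.2 equiv), DMF, 0 °C → rt (40 °C if needed), dark
Reagents that add atoms: N-bromosuccinimide, O=C1CCC(=O)N1Br
Why: Electrophilic aromatic bromination at C3, the most nucleophilic carbon, gives 9; a second bromine transfer to the carboxylate form of 9 should end as ipso substitution at C2 with loss of CO2 (electrophilic halodecarboxylation, the Hunsdiecker-type ipso-bromodecarboxylation known for electron-rich pyrrole and indole carboxylic acids); C5 and C7 are deactivated by the flanking bromines and should stay untouched.

## Compound list

1 | 2,4-dibromobenzaldehyde | O=Cc1ccc(Br)cc1Br | starting material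
2 | ethyl azidoacetate | CCOC(=O)CN=[N+]=[N-] | starting material
3 | ethyl 2-azido-3-(2,4-dibromophenyl)-3-hydroxypropanoate (aldol adduct, not isolated; mixture of racemic diastereomers, both stereocentres are erased within step 1) | CCOC(=O)C(N=[N+]=[N-])C(O)c1ccc(Br)cc1Br | intermediate
4 | ethyl (2Z)-2-azido-3-(2,4-dibromophenyl)prop-2-enoate | CCOC(=O)/C(N=[N+]=[N-])=C/c1ccc(Br)cc1Br | intermediate
5 | ethyl 2-(2,4-dibromophenyl)-2H-azirine-3-carboxylate (racemic, not isolated) | CCOC(=O)C1=NC1c1ccc(Br)cc1Br | intermediate
6 | ethyl 4,6-dibromo-1H-indole-2-carboxylate | CCOC(=O)c1cc2c(Br)cc(Br)cc2[nH]1 | intermediate
7 | ethyl 4,6-dibromo-1-methyl-1H-indole-2-carboxylate (not isolated) | CCOC(=O)c1cc2c(Br)cc(Br)cc2n1C | intermediate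
8 | 4,6-dibromo-1-methyl-1H-indole-2-carboxylic acid | Cn1c(C(=O)O)cc2c(Br)cc(Br)cc21 | intermediate
9 | 3,4,6-tribromo-1-methyl-1H-indole-2-carboxylic acid (not isolated) | Cn1c(C(=O)O)c(Br)c2c(Br)cc(Br)cc21 | intermediate
10 | 2,3,4,6-tetrabromo-1-methyl-1H-indole | Cn1c(Br)c(Br)c2c(Br)cc(Br)cc21 | target

## Step count and least certain steps

Total step count: 4. Longest linear sequence: 4 steps (1 → 4 → 6 → 8 → 10).

**Step 2 (key step).**
- What may go wrong: bimolecular decay of the azirine and nitrene (dimerisation, insertion into solvent C–H bonds, tar formation) in competition with ring closure, because the ortho bromine twists the aryl ring out of conjugation with the azadiene and slows the electrocyclisation. Unreacted azide may also accumulate if the feed runs faster than N2 loss.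
- Fallback: the free-nitrene thermolysis is replaced by catalytic nitrene transfer at a metal centre. Setting out from 4, Rh2(O2CC3F7)4 (dirhodium tetrakis(heptafluorobutyrate), a divalent rhodium carboxylate, 3–5 mol %) in toluene at 40–60 °C should give the indole directly and return to the route at 6. N2 is lost at rhodium, the metal-bound nitrene equivalent closes onto the same free ortho carbon, and the much lower temperature removes the thermal bimolecular pathways. No new compound is made (entry F0).

**Step 4.**
- What may go wrong: the sequence may stall after C3 substitution, because ipso attack at C2 of a ring that already carries three bromines is slow. Bromine may instead be delivered to C7 or, by a radical pathway, to the N-methyl group. Traces of water could divert the brominated indoleninium intermediate into oxidation at C2.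
- Fallback: the step is split into protodecarboxylation and dibromination. Setting out from 8, Ag2CO3 (10 mol %) and AcOH (5 mol %) in DMSO at 120 °C should remove the carboxyl group, leaving the aryl bromides alone, and give 4,6-dibromo-1-methyl-1H-indole F1 (identical with A5). NBS (2.05 equiv) in THF from −78 °C to rt should then brominate C3 and C2 in turn, the standard 2,3-dibromination of N-methylindoles, and return to the route at 10.

**Step 1.**
- What may go wrong: the ortho bromine hinders the carbonyl group, so the addition may stop at the aldol stage or revert. Ethoxide slowly decomposes the azidoacetate with loss of N2. The hydroxide set free in the dehydration can saponify the esters.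
- Fallback: addition and elimination are separated. Setting out from 1 and 2, a short reaction at −30 °C (NaOEt, EtOH, NH4Cl quench) should allow 3 to be isolated. MsCl and Et3N in CH2Cl2 at 0 °C should then convert it into ethyl 2-azido-3-(2,4-dibromophenyl)-3-[(methylsulfonyl)oxy]propanoate F2. F2 should lose methanesulfonate by E1cB under the excess amine and return to the route at 4.

## Further compounds

F0 | step 2 | none | none
F1 | step 4 | 4,6-dibromo-1-methyl-1H-indole | Cn1ccc2c(Br)cc(Br)cc21
F2 | step 1 | ethyl 2-azido-3-(2,4-dibromophenyl)-3-[(methylsulfonyl)oxy]propanoate | CCOC(=O)C(N=[N+]=[N-])C(OS(C)(=O)=O)c1ccc(Br)cc1Br
A1 | alternative 1 | 2,2-dimethyl-5-[(1-methyl-1H-pyrrol-2-yl)acetyl]-1,3-dioxane-4,6-dione | Cn1cccc1CC(=O)C1C(=O)OC(C)(C)OC1=O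
A2 | alternative 1 | 1-methyl-1H-indole-4,6-diol | Cn1ccc2c(O)cc(O)cc21
A3 | alternative 1 | 1-methyl-1H-indole-4,6-diyl bis(trifluoromethanesulfonate) | Cn1ccc2c(OS(=O)(=O)C(F)(F)F)cc(OS(=O)(=O)C(F)(F)F)cc21
A4 | alternative 2 | 3-(1-bromoethenyl)-2-(2,2-dibromoethenyl)-1-methyl-1H-pyrrole | Cn1ccc(C(Br)=C)c1C=C(Br)Br
A5 | alternative 2 | 4,6-dibromo-1-methyl-1H-indole | Cn1ccc2c(Br)cc(Br)cc21
A6 | alternative 3 | methyl (2E)-3-[(3,5-dibromophenyl)(methyl)amino]prop-2-enoate | COC(=O)/C=C/N(C)c1cc(Br)cc(Br)c1
A7 | alternative 3 | methyl 4,6-dibromo-1-methyl-1H-indole-3-carboxylate | COC(=O)c1cn(C)c2cc(Br)cc(Br)c12
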